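**Assumption:** the target, 4'-O-geranylisoliquiritigenin, has no sp3 stereocenters. The only stereochemical elements are the (E)-trisubstituted geranyl alkene and the (E)-enone, and both are carried through unchanged. No rings are formed, so the route assembles the skeleton by alkylation and then C–C bond formation.

**Retrosynthesis**
- The enone C=C is disconnected by Claisen–Schmidt (aldol condensation) into 4-geranyloxy-2-hydroxyacetophenone (4) and 4-hydroxybenzaldehyde (3).
- The aryl geranyl ether is disconnected by Williamson etherification into 2',4'-dihydroxyacetophenone (1) and geranyl bromide (2).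
- Alkylation is selective for the 4-OH because the 2-OH is hydrogen-bonded to the ketone and less acidic and less nucleophilic.
- The route is 2 steps, with both starting materials and the aldehyde commercial.

**Step 1**
Reactants: 1 (2',4'-dihydroxyacetophenone, resacetophenone) and 2 ((2E)-geranyl bromide, 1-bromo-3,7-dimethylocta-2,6-diene, E)
Product: 4, 1-[2-hydroxy-4-(((2E)-3,7-dimethylocta-2,6-dienyl)oxy)phenyl]ethan-1-one
Conditions: 2 (1.1 equiv), CsHCO3 (or KHCO3/KI), MeCN, 80 °C, 6–12 h
Reagents that add atoms: geranyl bromide, CC(C)=CCC/C(C)=C/CBr (delivers the geranyl group)
Why: Williamson O-alkylation (SN2) with a mild bicarbonate base deprotonates only the more acidic, non-chelated 4-OH. The chelated 2-OH stays free, and the primary allylic bromide reacts without touching the alkene geometry, so no stereocenters are involved.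

**Step 2**
Reactants: 4 and 3 (4-hydroxybenzaldehyde)
Product: 5, (E)-1-[4-(geranyloxy)-2-hydroxyphenyl]-3-(4-hydroxyphenyl)prop-2-en-1-one (target)
Conditions: 3 (1.2 equiv), 50% aq. KOH (about 5 equiv) in EtOH, rt, 24–48 h, then cool and acidify with 1 M HCl to pH about 3–4
Reagents that add atoms: none (the aldol condensation loses H2O)
Why: Claisen–Schmidt condensation. The acetophenone enolate adds to the aldehyde, and E1cB dehydration gives the conjugated enone with the thermodynamically favoured (E) geometry. Excess base covers the two phenols, including the 4-hydroxybenzaldehyde phenolate, and the aryl geranyl ether and its alkenes are base-stable. The mild acidic quench avoids allylic ether cleavage.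

**Check of the route against the target**
- Target SMILES: CC(C)=CCC/C(C)=C/COc1ccc(C(=O)/C=C/c2ccc(O)cc2)c(O)c1.
- It is a 4'-O-geranyl ether, with a free 2'-OH ortho to the carbonyl, a free 4-OH on ring B, an (E)-enone and an (E)-geranyl alkene.
- Formula: C18H24O3 (4) + C7H6O2 (3) − H2O = C25H28O4, which matches the target.
- The geranyl group sits para to the carbonyl, as in 4, and the 2-OH is untouched.
- The alkenes are not reduced or isomerised, and no protecting groups are needed.
- No stereocenters need to be set.

**Compound list**
1 | 2',4'-dihydroxyacetophenone | CC(=O)c1ccc(O)cc1O | starting material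
2 | (E)-geranyl bromide | CC(C)=CCC/C(C)=C/CBr | starting material
3 | 4-hydroxybenzaldehyde | O=Cc1ccc(O)cc1 | starting material
4 | 4'-O-geranyl-2',4'-dihydroxyacetophenone | CC(C)=CCC/C(C)=C/COc1ccc(C(C)=O)c(O)c1 | intermediate
5 | 4'-O-geranylisoliquiritigenin | CC(C)=CCC/C(C)=C/COc1ccc(C(=O)/C=C/c2ccc(O)cc2)c(O)c1 | target

**Total steps:** 2. **Longest linear sequence:** 2.

**Three steps most likely to fail**
1. **Step 1, regioselectivity.** Over-alkylation (2,4-bis-ether) or 2-O-alkylation could occur, or C-alkylation.
   - Fallback: Mitsunobu etherification of 1 with geraniol, PPh3 and DIAD in THF. This uses the greater acidity of the 4-OH and avoids alkyl halide and strong base.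
2. **Step 2, free-phenol aldehyde.** The phenolate of 4-hydroxybenzaldehyde is a poor electrophile, so conversion and yield may be low.
   - Fallback: use 4-(methoxymethoxy)benzaldehyde in the condensation. Then remove the MOM group under mild, non-protic-acid conditions, such as MgBr2·OEt2 with a thiol scavenger.
3. **Step 2, side reactions of the 2'-hydroxychalcone.** Oxa-Michael cyclisation to the 7-O-geranylflavanone, or acid-induced geranyl ether cleavage or isomerisation, could occur on prolonged base exposure or acidic workup.
   - Fallback: change the bond formation. Run an aryl-directed Wittig or HWE olefination between a protected 4-hydroxybenzaldehyde and a phosphonate derived from 4, under non-equilibrating conditions. Alternatively, make isoliquiritigenin first and then do a late, selective 4'-O-geranylation.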